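**Plan**
Numbering: ring A is C1 (ether O), C2 (OH), C3 (H), C4 (Br), C5 (H), C6 (Br); ring B is C1' (ether O), C2' (OH), C3' (H), C4', C5', C6' (all Br).
Feature: in ring B the contiguous C4'-C5'-C6' tribromide plus C3' are the four carbons of a brominated thiophene, and C1'(OAr)-C2'(OH) is the two-carbon unit of an aryloxyacetic acid. A CO2Me group placed on C3' polarises the diene and is later lost as CO2.
Retrosynthesis: C3'-H goes back to C3'-CO2H and the phenols to methyl ether and ester. Ring B is then cut at C1'-C6' and C2'-C3' ([4+2], with loss of SO2 and Me3SiOH). Last, the O-CH2 bond of the aryloxyacetic acid and the C-CO2Me bond of the thiophene ester are cut.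
Forward: ring A is bought complete. The ketene acetal (steps 1-2) and the thiophene dioxide (steps 3-4) are joined in step 5, which builds ring B as a salicylate. Steps 6-7 free the phenols and remove the carboxyl group.
Stereochemistry: the target is achiral with no stereocentre; the sp3 centres of the cycloadduct vanish on aromatisation.

Key step: step 5

Assumption: 2,4-dibromo-6-methoxyphenol (4,6-dibromoguaiacol) is taken as a catalogue compound, as is 3,5-dibromo-2-fluorobenzaldehyde, which is used only in a fallback.

**Step 1**
Reactants: 1 2,4-dibromo-6-methoxyphenol; 2 bromoacetic acid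
Product: 3 2-(2,4-dibromo-6-methoxyphenoxy)acetic acid
Conditions: NaOH (3 equiv), 2 (1.5 equiv), H2O, reflux; then aq HCl to pH 1
Reagents that add atoms: none
Why: Williamson ether synthesis, in which the phenoxide displaces bromide from bromoacetate (SN2) as in the standard preparation of polyhalogenated aryloxyacetic acids; the two ortho substituents slow but do not block O-alkylation.

**Step 2**
Reactants: 3 2-(2,4-dibromo-6-methoxyphenoxy)acetic acid
Product: 5 2-(2,4-dibromo-6-methoxyphenoxy)ketene bis(trimethylsilyl) acetal, via trimethylsilyl ester 4 (not isolated)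
Conditions: LiN(SiMe3)2 (1.0 equiv), Me3SiCl (1.05 equiv), THF, 0 °C; then Me3SiCl (1.3 equiv), LiN(SiMe3)2 (1.15 equiv), -78 °C → 0 °C; pentane, filtration under Ar, used crude
Reagents that add atoms: chlorotrimethylsilane, C[Si](C)(C)Cl
Why: Ainsworth-type formation of a ketene bis(silyl) acetal, in which the carboxylate is O-silylated and the silyl ester is enolised by the hindered amide in the presence of Me3SiCl and trapped on oxygen; LiN(SiMe3)2 is too weak a base to metalate the bromoarene and does not exchange aryl bromides.

**Step 3**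
Reactants: 6 tetrabromothiophene; 7 methyl chloroformate
Product: 9 methyl 3,4,5-tribromothiophene-2-carboxylate, via thienylmagnesium chloride 8 (not isolated)
Conditions: iPrMgCl·LiCl (1.05 equiv), THF, -40 °C → -20 °C; then added to 7 (3 equiv), THF, -40 °C → rt
Reagents that add atoms: none
Why: Br/Mg exchange of tetrabromothiophene is selective for an alpha position (the most stabilised thienyl anion), and acylation of the Grignard reagent by inverse addition to excess chloroformate stops at the ester.

**Step 4**
Reactants: 9 methyl 3,4,5-tribromothiophene-2-carboxylate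
Product: 11 methyl 3,4,5-tribromothiophene-2-carboxylate 1,1-dioxide, via thiophene 1-oxide 10 (not isolated)
Conditions: H2O2·urea (6 equiv), (CF3CO)2O (8 equiv), MeCN, 0 °C → rt
Reagents that add atoms: trifluoroperacetic acid (made in the flask from H2O2·urea and trifluoroacetic anhydride), OOC(=O)C(F)(F)F
Why: S-oxidation by anhydrous trifluoroperacetic acid, the established oxidant for taking halogen- and acyl-substituted thiophenes through the S-oxide to the 1,1-dioxide; the fully substituted ring cannot dimerise as simple thiophene dioxides do.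

**Step 5**
Reactants: 5 2-(2,4-dibromo-6-methoxyphenoxy)ketene bis(trimethylsilyl) acetal; 11 methyl 3,4,5-tribromothiophene-2-carboxylate 1,1-dioxide
Product: 15 methyl 4,5,6-tribromo-3-(2,4-dibromo-6-methoxyphenoxy)-2-hydroxybenzoate, via bridged sulfone cycloadduct 12 (not isolated), via bis(silyloxy)cyclohexadiene 13 (not isolated), via aryl trimethylsilyl ether 14 (not isolated)
Conditions: 5 (1.5 equiv), toluene, 0 °C → rt, then 80 °C; then 1 M HCl, THF, rt
Reagents that add atoms: none
Why: An asynchronous inverse-electron-demand [4+2] cycloaddition is expected in which the nucleophilic CH(OAr) carbon of 5 (future C1') bonds first to the C-Br terminus of diene 11 (future C6'), the terminus with the largest LUMO coefficient because it is remote from the ester, while the charge building at the other terminus (future C3') is stabilised by SO2 and CO2Me and closes onto the bis(silyloxy)carbenium carbon (future C2'). The closest known reaction type is the cycloaddition of tetrahalothiophene 1,1-dioxides with electron-rich alkenes followed by SO2 extrusion and aromatising elimination, and the same orientation (acetal carbon next to the ester-bearing carbon) is the one by which ketene acetals and 3-carbomethoxy-2-pyrones give salicylates. Ring B closes as a six-membered carbocycle in this [4+2] event (bridged sulfone 12), retro-cheletropic loss of SO2 then opens the bridge to cyclohexadiene 13, and 1,2-elimination of Me3SiOH with the only ring hydrogen (on C1') gives silyl ether 14, which the acidic work-up cleaves to phenol 15. No stereocentre is retained, since the sp3 carbons of 12 and 13 all become aromatic. The selectivity required is regiochemical (C1' beside C-Br, C2' beside the carboxyl-bearing carbon) and is secured by pairing the polarised ketene acetal with the ester-polarised diene, while aromatisation is unambiguous because C2' and C6' carry no hydrogen, so ArOH cannot be expelled. Toluene and a low starting temperature are chosen to keep the two bond formations concerted and to suppress zwitterion-derived Michael, vinylic-substitution or bromine-transfer products.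

**Step 6**
Reactants: 15 methyl 4,5,6-tribromo-3-(2,4-dibromo-6-methoxyphenoxy)-2-hydroxybenzoate
Product: 16 4,5,6-tribromo-3-(2,4-dibromo-6-hydroxyphenoxy)-2-hydroxybenzoic acid
Conditions: BBr3 (6 equiv), CH2Cl2, -78 °C → rt (40 °C if needed); then H2O
Reagents that add atoms: none
Why: Lewis-acid dealkylation, in which BBr3 cleaves the aryl methyl ether and, in excess at room temperature, the methyl ester as well by bromide attack at the unhindered O-CH3 carbon of the boron-chelated salicylate; the acidic medium also avoids the base-induced Smiles-type aryl migration to which ortho-hydroxy diaryl ethers with a polybrominated ring are prone, which is why no hydroxide saponification is used.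

**Step 7**
Reactants: 16 4,5,6-tribromo-3-(2,4-dibromo-6-hydroxyphenoxy)-2-hydroxybenzoic acid
Product: 17 3,4,5-tribromo-2-(2,4-dibromo-6-hydroxyphenoxy)phenol (target)
Conditions: Ag2CO3 (10 mol %), AcOH (5 mol %), DMSO, 120 °C
Reagents that add atoms: none
Why: Silver-catalysed protodecarboxylation of a benzoic acid flanked by OH and Br, in which the carboxylate of monovalent silver extrudes CO2 (accelerated by both ortho substituents) and the arylsilver is protonated to leave C3'-H; aryl bromides are inert under these conditions.

**Compound list**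
1 | 2,4-dibromo-6-methoxyphenol | COc1cc(Br)cc(Br)c1O | starting material
2 | bromoacetic acid | OC(=O)CBr | starting material
3 | 2-(2,4-dibromo-6-methoxyphenoxy)acetic acid | COc1cc(Br)cc(Br)c1OCC(=O)O | intermediate
4 | trimethylsilyl 2-(2,4-dibromo-6-methoxyphenoxy)acetate (not isolated) | COc1cc(Br)cc(Br)c1OCC(=O)O[Si](C)(C)C | intermediate
5 | 2-(2,4-dibromo-6-methoxyphenoxy)ketene bis(trimethylsilyl) acetal | COc1cc(Br)cc(Br)c1OC=C(O[Si](C)(C)C)O[Si](C)(C)C | intermediate
6 | tetrabromothiophene | Brc1sc(Br)c(Br)c1Br | starting material
7 | methyl chloroformate | COC(=O)Cl | starting material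
8 | (3,4,5-tribromothiophen-2-yl)magnesium chloride (not isolated) | Cl[Mg]c1sc(Br)c(Br)c1Br | intermediate
9 | methyl 3,4,5-tribromothiophene-2-carboxylate | COC(=O)c1sc(Br)c(Br)c1Br | intermediate
10 | methyl 3,4,5-tribromothiophene-2-carboxylate 1-oxide (racemic, not isolated) | COC(=O)C1=C(Br)C(Br)=C(Br)S1=O | intermediate
11 | methyl 3,4,5-tribromothiophene-2-carboxylate 1,1-dioxide | COC(=O)C1=C(Br)C(Br)=C(Br)S1(=O)=O | intermediate
12 | methyl 4,5,6-tribromo-3-(2,4-dibromo-6-methoxyphenoxy)-2,2-bis(trimethylsilyloxy)-7-thiabicyclo[2.2.1]hept-5-ene-1-carboxylate 7,7-dioxide (racemic diastereomer mixture, not isolated) | COC(=O)C12C(Br)=C(Br)C(Br)(C(Oc3c(OC)cc(Br)cc3Br)C1(O[Si](C)(C)C)O[Si](C)(C)C)S2(=O)=O | intermediate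
13 | methyl 2,3,4-tribromo-5-(2,4-dibromo-6-methoxyphenoxy)-6,6-bis(trimethylsilyloxy)cyclohexa-1,3-diene-1-carboxylate (racemic, not isolated) | COC(=O)C1=C(Br)C(Br)=C(Br)C(Oc2c(OC)cc(Br)cc2Br)C1(O[Si](C)(C)C)O[Si](C)(C)C | intermediate
14 | methyl 4,5,6-tribromo-3-(2,4-dibromo-6-methoxyphenoxy)-2-(trimethylsilyloxy)benzoate (not isolated) | COC(=O)c1c(O[Si](C)(C)C)c(Oc2c(OC)cc(Br)cc2Br)c(Br)c(Br)c1Br | intermediate
15 | methyl 4,5,6-tribromo-3-(2,4-dibromo-6-methoxyphenoxy)-2-hydroxybenzoate | COC(=O)c1c(O)c(Oc2c(OC)cc(Br)cc2Br)c(Br)c(Br)c1Br | intermediate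
16 | 4,5,6-tribromo-3-(2,4-dibromo-6-hydroxyphenoxy)-2-hydroxybenzoic acid | OC(=O)c1c(O)c(Oc2c(O)cc(Br)cc2Br)c(Br)c(Br)c1Br | intermediate
17 | 3,4,5-tribromo-2-(2,4-dibromo-6-hydroxyphenoxy)phenol | Oc1cc(Br)cc(Br)c1Oc1c(O)cc(Br)c(Br)c1Br | target

**Step count and risks**
Total steps: 7. Longest linear sequence: 5 steps (steps 1, 2, 5, 6, 7 or steps 3, 4, 5, 6, 7).

Steps most likely to fail:

1. Step 5. The two bond formations may not stay concerted. After the first C-C bond the zwitterion can be diverted by silyl transfer, by bromide expulsion at the beta carbon, or by bromine transfer to the electron-rich acetal, so that ring B does not close; the orientation could also erode. Fallback: the diaryl ether is made by substitution, setting out from 1 and returning at 17, with the ring of 1 now serving as ring B.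
   - Bromination of 1 para to the methoxy group (Br2, AcOH) should give 2,3,4-tribromo-6-methoxyphenol F1.
   - SNAr of its phenoxide on commercial 3,5-dibromo-2-fluorobenzaldehyde (Cs2CO3, DMAc, 100 °C) would give 3,5-dibromo-2-(2,3,4-tribromo-6-methoxyphenoxy)benzaldehyde F2.
   - Baeyer-Villiger oxidation (mCPBA, CH2Cl2) leads to 3,5-dibromo-2-(2,3,4-tribromo-6-methoxyphenoxy)phenyl formate F3, and acidic methanolysis (HCl, MeOH) to 3,5-dibromo-2-(2,3,4-tribromo-6-methoxyphenoxy)phenol F4.
   - BBr3 in CH2Cl2 then gives 17.

2. Step 4. Oxygen transfer to the strongly deactivated sulfur may stall at the thiophene or S-oxide stage, or the peracid may degrade the dioxide once formed. Fallback: silicon replaces the ester as the traceless group on C3', setting out from 6 and returning at 17.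
   - Metalation of 6 as in step 3 and a quench with Me3SiCl should give (3,4,5-tribromothiophen-2-yl)trimethylsilane F5.
   - This far less deactivated thiophene should be oxidised by mCPBA (1,2-dichloroethane, reflux) to 3,4,5-tribromo-2-(trimethylsilyl)thiophene 1,1-dioxide F6.
   - Cycloaddition with 5 under the conditions of step 5 would give 3,4,5-tribromo-2-(2,4-dibromo-6-methoxyphenoxy)-6-(trimethylsilyl)phenol F7. Orientation here rests on attack at the less hindered C-Br terminus and on the same, weaker, LUMO polarisation.
   - Ipso-protodesilylation ortho to the hydroxyl group (CF3CO2H, CH2Cl2) gives 3,4,5-tribromo-2-(2,4-dibromo-6-methoxyphenoxy)phenol F8, and BBr3 gives 17. No decarboxylation is needed.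

3. Step 2. Enolisation of the silyl ester may be incomplete, silylation may go to carbon, and the bis-silyl acetal, which cannot be purified, may hydrolyse on handling. Fallback: a sturdier mixed ketene acetal from the methyl ester, setting out from 1 and returning at 16.
   - Alkylation of 1 with methyl bromoacetate (K2CO3, acetone, reflux) gives methyl 2-(2,4-dibromo-6-methoxyphenoxy)acetate F9.
   - LiN(SiMe3)2 and Me3SiCl (THF, -78 °C) give 2-(2,4-dibromo-6-methoxyphenoxy)ketene methyl trimethylsilyl acetal F10.
   - Cycloaddition with 11 as in step 5, with aromatisation by loss of Me3SiOH, should give methyl 4,5,6-tribromo-3-(2,4-dibromo-6-methoxyphenoxy)-2-methoxybenzoate F11.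
   - Under the BBr3 conditions of step 6, F11 is converted into 16. Any 15 formed by the alternative loss of methanol enters step 6 in the same way.

**Further compounds**
F1 | step 5 | 2,3,4-tribromo-6-methoxyphenol | COc1cc(Br)c(Br)c(Br)c1O
F2 | step 5 | 3,5-dibromo-2-(2,3,4-tribromo-6-methoxyphenoxy)benzaldehyde | COc1cc(Br)c(Br)c(Br)c1Oc1c(Br)cc(Br)cc1C=O
F3 | step 5 | 3,5-dibromo-2-(2,3,4-tribromo-6-methoxyphenoxy)phenyl formate | COc1cc(Br)c(Br)c(Br)c1Oc1c(Br)cc(Br)cc1OC=O
F4 | step 5 | 3,5-dibromo-2-(2,3,4-tribromo-6-methoxyphenoxy)phenol | COc1cc(Br)c(Br)c(Br)c1Oc1c(Br)cc(Br)cc1O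
F5 | step 4 | (3,4,5-tribromothiophen-2-yl)trimethylsilane | C[Si](C)(C)c1sc(Br)c(Br)c1Br
F6 | step 4 | 3,4,5-tribromo-2-(trimethylsilyl)thiophene 1,1-dioxide | C[Si](C)(C)C1=C(Br)C(Br)=C(Br)S1(=O)=O
F7 | step 4 | 3,4,5-tribromo-2-(2,4-dibromo-6-methoxyphenoxy)-6-(trimethylsilyl)phenol | COc1cc(Br)cc(Br)c1Oc1c(O)c([Si](C)(C)C)c(Br)c(Br)c1Br
F8 | step 4 | 3,4,5-tribromo-2-(2,4-dibromo-6-methoxyphenoxy)phenol | COc1cc(Br)cc(Br)c1Oc1c(O)cc(Br)c(Br)c1Br
F9 | step 2 | methyl 2-(2,4-dibromo-6-methoxyphenoxy)acetate | COC(=O)COc1c(OC)cc(Br)cc1Br
F10 | step 2 | 2-(2,4-dibromo-6-methoxyphenoxy)ketene methyl trimethylsilyl acetal (E/Z mixture) | COC(=COc1c(OC)cc(Br)cc1Br)O[Si](C)(C)C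
F11 | step 2 | methyl 4,5,6-tribromo-3-(2,4-dibromo-6-methoxyphenoxy)-2-methoxybenzoate | COC(=O)c1c(OC)c(Oc2c(OC)cc(Br)cc2Br)c(Br)c(Br)c1Br
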